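## Retrosynthetic overview

- Isochromene numbering is used throughout (C1, O2, C3, C4, C4a, C5 to C8, C8a). The stearate is cut last from the tertiary C7 alcohol.
- The key disconnection is the C7–C8 bond of the carbocycle. The feature that allows it is the acyloin unit O=C8–C7(OH)(CH3) held between the C6 ketone and C8a. It is read as a crossed benzoin between a formyl group on C8a (the vinylogous formate of the dihydropyran ring) and the methyl-ketone end (C7) of a C6/C7 1,2-dione on the exocyclic C4a=C5 alkene. Two carbonyl carbons of like polarity are joined by carbene umpolung, which closes the ring and sets the fully substituted C7 centre.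
- Ring order: the dihydropyran ring (O2, C1, C8a, C4a, C4, C3) is made first, by palladium-catalysed reductive 6-exo-dig cyclisation (C8a–C4a bond) of a bromo enol ether. The carbocycle (C4a, C5, C6, C7, C8, C8a) is closed second, in the key step.
- Building blocks: (R)-pent-4-yn-2-ol (C3 stereocentre, C4, C4a, C5), methyl 2,2-dimethoxypropanoate (C6, C7 and its methyl, the dione masked as a ketal), 2-bromomalonaldehyde (C1, C8a, C8) and octadecanoyl chloride.

Key step: step 5

Remark 1: the acyl group is read as unbranched octadecanoyl (stearoyl) and the configuration as (3R,7R).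

Remark 2: the antipode of the triazolium salt in step 5 is not assigned in advance. Its sense of induction on this substrate is to be confirmed on first use (the C7 epimers are diastereomers).

## Route

Step 1
Reactants: 1 (R)-pent-4-yn-2-ol; 2 methyl 2,2-dimethoxypropanoate
Product: 4 (7R)-7-hydroxy-2,2-dimethoxyoct-4-yn-3-one, via dilithio alkoxide acetylide 3 (not isolated)
Conditions: n-BuLi (2.1 equiv), THF, −78 to −20 °C; then 2 (1.2 equiv), −78 °C; aq. NH4Cl, −78 °C
Reagents that add atoms: none
Why: C-acylation of a lithium acetylide by an ester, in which the acetylide carbon of the O,C-dilithio species is the better nucleophile, the two α-methoxy groups hold the chelated tetrahedral intermediate until the quench so that a second addition is not expected, and the C3 stereocentre of 1 is not touched.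

Step 2
Reactants: 4 (7R)-7-hydroxy-2,2-dimethoxyoct-4-yn-3-one; 5 2-bromomalonaldehyde
Product: 6 (2Z)-2-bromo-3-{[(2R)-7,7-dimethoxy-6-oxooct-4-yn-2-yl]oxy}prop-2-enal
Conditions: 5 (1.3 equiv), p-TsOH·H2O (3 mol%), cyclohexane–toluene, reflux, Dean–Stark
Reagents that add atoms: none
Why: Acid-catalysed enol etherification (a vinylogous Fischer esterification) of the enolised dialdehyde by the secondary alcohol, the known way to 3-alkoxy-2-bromoacroleins, which leaves the carbinol C–O bond intact (C3 retained) and should settle in the Z geometry with the alkoxy group trans to the formyl group, as step 3 requires.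

Step 3
Reactants: 6 (2Z)-2-bromo-3-{[(2R)-7,7-dimethoxy-6-oxooct-4-yn-2-yl]oxy}prop-2-enal
Product: 7 (2R,4E)-4-(3,3-dimethoxy-2-oxobutylidene)-2-methyl-3,4-dihydro-2H-pyran-5-carbaldehyde
Conditions: Pd(OAc)2 (5 mol%), PPh3 (15 mol%), HCO2Na (1.5 equiv), DMF, 70 °C
Reagents that add atoms: none
Why: Reductive Heck-type cyclisation (cyclisation with hydride capture), in which oxidative addition of the C–Br bond to zerovalent palladium, 6-exo-dig syn-carbopalladation of the ynone (C8a–C4a bond), formate-for-bromide exchange, loss of CO2 and C–H reductive elimination should give the exocyclic alkene, expected as the E isomer from syn addition, without touching C3.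

Step 4
Reactants: 7 (2R,4E)-4-(3,3-dimethoxy-2-oxobutylidene)-2-methyl-3,4-dihydro-2H-pyran-5-carbaldehyde
Product: 8 (2R,4E)-4-(2,3-dioxobutylidene)-2-methyl-3,4-dihydro-2H-pyran-5-carbaldehyde
Conditions: TFA–H2O–CH2Cl2 (4:1:10), 0 °C to rt
Reagents that add atoms: water, O
Why: Acid-catalysed ketal hydrolysis frees the C7 ketone, the push–pull vinylogous formate being expected to survive because hydration at C1 is reversible and recloses the ring, and protonation at the C6 carbonyl gives the C4a–C5 bond single-bond character so that 8 should be obtained as an equilibrating E/Z pair (drawn as E).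

Step 5
Reactants: 8 (2R,4E)-4-(2,3-dioxobutylidene)-2-methyl-3,4-dihydro-2H-pyran-5-carbaldehyde
Product: 10 (3R,7R)-7-hydroxy-3,7-dimethyl-3,4-dihydro-6H-isochromene-6,8(7H)-dione, via Z-configured dione aldehyde 9 (not isolated)
Conditions: cis-2-(pentafluorophenyl)-5a,10b-dihydro-4H,6H-indeno[2,1-b][1,2,4]triazolo[4,3-d][1,4]oxazin-2-ium tetrafluoroborate (10 mol%, used as whichever enantiomer delivers the 7R alcohol), DABCO (20 mol%), toluene (0.05 M), 25–40 °C, argon
Reagents that add atoms: none
Why: Proposed new method: the chiral triazolylidene adds to the formyl group on C8a and proton transfer gives the Breslow enaminol, whose C8 attacks the C7 carbonyl of the dione in the Z isomer 9 (E and Z should interconvert because DABCO or the free carbene adds reversibly at C1 and so lowers the C4a=C5 bond order), and loss of the carbene leaves the C8 ketone and the tertiary C7 alcohol. The closest known reaction type is the carbene-catalysed enantioselective intramolecular crossed benzoin of an aldehyde with a ketone to six-membered tertiary α-ketols; new here are a vinylogous-formate aldehyde as donor and a conjugated 1,2-dione as acceptor. The carbocycle closes in a 6-exo-trig mode onto the C7 carbonyl. C7 is the only new stereocentre and is set by the catalyst: in the ring-forming transition state the azolium lies on one face of the nascent ring and the enol O–H hydrogen-bonds to the C7 carbonyl oxygen on the other, so the aminoindanol wall of the catalyst decides which face is used, the remote C3 centre having no influence. The step needs attack at C7 and not at C6, and acyl-anion and not homoenolate (C1) reactivity: C6 is a deactivated, doubly vinylogous ester carbonyl that could only close a five-membered ring reversibly, and the electron-poor N-pentafluorophenyl carbene together with the oxygen substituent on C1 disfavours the homoenolate path.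

Step 6
Reactants: 10 (3R,7R)-7-hydroxy-3,7-dimethyl-3,4-dihydro-6H-isochromene-6,8(7H)-dione; 11 octadecanoyl chloride
Product: 12 (3R,7R)-3,7-dimethyl-6,8-dioxo-3,4,7,8-tetrahydro-6H-isochromen-7-yl octadecanoate
Conditions: 11 (1.5 equiv), DMAP (0.2 equiv), Et3N (2.0 equiv), CH2Cl2, 0 °C to rt
Reagents that add atoms: none
Why: DMAP-catalysed acylation through the N-acylpyridinium salt, well precedented for the tertiary C7 hydroxyl of azaphilone-type isochromenediones, should give the ester with the C7 configuration unchanged because the C7–O bond is not broken.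

## Compound list

1 | (R)-pent-4-yn-2-ol | C[C@@H](O)CC#C | starting material
2 | methyl 2,2-dimethoxypropanoate | COC(=O)C(C)(OC)OC | starting material
3 | O,C-dilithio derivative of 1 (dilithium alkoxide acetylide) | [Li+].[Li+].C[C@@H]([O-])CC#[C-] | intermediate
4 | (7R)-7-hydroxy-2,2-dimethoxyoct-4-yn-3-one | C[C@@H](O)CC#CC(=O)C(C)(OC)OC | intermediate
5 | 2-bromomalonaldehyde (2-bromopropanedial) | O=CC(Br)C=O | starting material
6 | (2Z)-2-bromo-3-{[(2R)-7,7-dimethoxy-6-oxooct-4-yn-2-yl]oxy}prop-2-enal | O=C/C(Br)=C/O[C@H](C)CC#CC(=O)C(C)(OC)OC | intermediate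
7 | (2R,4E)-4-(3,3-dimethoxy-2-oxobutylidene)-2-methyl-3,4-dihydro-2H-pyran-5-carbaldehyde | C[C@@H]1C/C(=C\C(=O)C(C)(OC)OC)C(C=O)=CO1 | intermediate
8 | (2R,4E)-4-(2,3-dioxobutylidene)-2-methyl-3,4-dihydro-2H-pyran-5-carbaldehyde | C[C@@H]1C/C(=C\C(=O)C(C)=O)C(C=O)=CO1 | intermediate
9 | (2R,4Z)-4-(2,3-dioxobutylidene)-2-methyl-3,4-dihydro-2H-pyran-5-carbaldehyde | C[C@@H]1C/C(=C/C(=O)C(C)=O)C(C=O)=CO1 | intermediate
10 | (3R,7R)-7-hydroxy-3,7-dimethyl-3,4-dihydro-6H-isochromene-6,8(7H)-dione | O[C@]1(C)C(=O)C=C2C[C@@H](C)OC=C2C1=O | intermediate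
11 | octadecanoyl chloride | CCCCCCCCCCCCCCCCCC(=O)Cl | starting material
12 | (3R,7R)-3,7-dimethyl-6,8-dioxo-3,4,7,8-tetrahydro-6H-isochromen-7-yl octadecanoate | CCCCCCCCCCCCCCCCCC(=O)O[C@]1(C)C(=O)C=C2C[C@@H](C)OC=C2C1=O | target

## Step count and risks

Total step count: 6. Longest linear sequence: 6 steps (from 1).

**Step 5 (the proposed new method, ranked first).**
- What may go wrong: the carbene may use the enal as a homoenolate and bond C1 instead of C8 to C7; the Breslow carbon may add to the C6 carbonyl and give a five-membered ketol; E-to-Z equilibration of the exocyclic alkene may be too slow; or facial selection at C7 may be poor.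
- Fallback (known chemistry, same C7–C8 ring closure, reductive umpolung of the dione by phosphorus in place of carbene umpolung of the aldehyde): it sets out from 8. P(OMe)3 (1.1 equiv, CH2Cl2, 0 °C to rt) adds to the 1,2-dione (Kukhtin–Ramirez addition), and the C7 terminus of the oxyphosphonium enolate condenses with the neighbouring formyl group (Ramirez carbonyl condensation) to give the cyclic trimethoxyphosphorane of the C7,C8-diol F1. Hydrolysis in aqueous THF should release (3R)-7,8-dihydroxy-3,7-dimethyl-3,4,7,8-tetrahydro-6H-isochromen-6-one F2 as a mixture of isomers at C7 and C8. MnO2 (CH2Cl2, rt) oxidises the allylic C8 carbinol and brings the route back at 10. Without catalyst control 10 would form together with its C7 epimer, from which it is separated by chromatography, the two being diastereomers through C3.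

**Step 3.**
- What may go wrong: hydrodebromination before ring closure, conjugate reduction of the ynone by the palladium hydride, or decomposition of the α-bromo enal under the reducing conditions.
- Fallback (cross-coupling in place of cyclisation; the pyran ring is then closed at oxygen): it sets out from 4. NaI/AcOH (rt) adds HI anti across the ynone to give (4Z,7R)-7-hydroxy-5-iodo-2,2-dimethoxyoct-4-en-3-one F3. Suzuki–Miyaura coupling with 4-(4,4,5,5-tetramethyl-1,3,2-dioxaborolan-2-yl)-1,2-oxazole (PdCl2(dppf), KF, dioxane–H2O, 50 °C; a mild base so that the 3-unsubstituted isoxazole is not opened) gives (4Z,7R)-7-hydroxy-2,2-dimethoxy-5-(1,2-oxazol-4-yl)oct-4-en-3-one F4, in which the isoxazole is a masked aminomethylene aldehyde. Reductive N–O cleavage with Mo(CO)6 (MeCN–H2O, 80 °C) gives the enamino aldehyde (3Z)-2-(aminomethylidene)-3-[(2R)-2-hydroxypropyl]-6,6-dimethoxy-5-oxohept-3-enal F5. TFA–H2O then lets the C3 hydroxyl displace ammonia at the aminomethylene carbon (closing the O2–C1 bond of the dihydropyran) and hydrolyses the ketal, so the detour comes back at 8 and bypasses steps 2 to 4.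

**Step 4.**
- What may go wrong: hydration and ring opening of the vinylogous formate, acid-promoted migration of the exocyclic double bond into the ring (a 2H-pyran that can open and erode C3), or aldol-type self-condensation of the freed dione.
- Fallback (oxidative in place of hydrolytic unmasking of C7): it sets out from 1. The dilithio species 3 is acylated with ethyl (2S)-2-[(tert-butyldimethylsilyl)oxy]propanoate to give (2S,7R)-2-[(tert-butyldimethylsilyl)oxy]-7-hydroxyoct-4-yn-3-one F6. The conditions of steps 2 and 3 convert it into (2Z)-2-bromo-3-{[(2R,7S)-7-[(tert-butyldimethylsilyl)oxy]-6-oxooct-4-yn-2-yl]oxy}prop-2-enal F7 and then into (2R,4E)-4-{(3S)-3-[(tert-butyldimethylsilyl)oxy]-2-oxobutylidene}-2-methyl-3,4-dihydro-2H-pyran-5-carbaldehyde F8. HF·pyridine (THF, 0 °C) removes the silyl group to give (2R,4E)-4-[(3S)-3-hydroxy-2-oxobutylidene]-2-methyl-3,4-dihydro-2H-pyran-5-carbaldehyde F9, and Dess–Martin periodinane (CH2Cl2, NaHCO3, rt) oxidises the α-ketol to the dione, so the detour comes back at 8 without aqueous acid.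

Further compounds
F1 | step 5 | cyclic trimethoxyphosphorane of the C7,C8-diol (2,2,2-trimethoxy-1,3,2-dioxaphospholane fused at C7–C8 of the (3R)-3,7-dimethyl-3,4,7,8-tetrahydro-6H-isochromen-6-one core) | C[C@@H]1CC2=CC(=O)C3(C)OP(OC)(OC)(OC)OC3C2=CO1
F2 | step 5 | (3R)-7,8-dihydroxy-3,7-dimethyl-3,4,7,8-tetrahydro-6H-isochromen-6-one (mixture of C7 and C8 isomers) | C[C@@H]1CC2=CC(=O)C(C)(O)C(O)C2=CO1
F3 | step 3 | (4Z,7R)-7-hydroxy-5-iodo-2,2-dimethoxyoct-4-en-3-one | C[C@@H](O)C/C(I)=C/C(=O)C(C)(OC)OC
F4 | step 3 | (4Z,7R)-7-hydroxy-2,2-dimethoxy-5-(1,2-oxazol-4-yl)oct-4-en-3-one | C[C@@H](O)C/C(=C/C(=O)C(C)(OC)OC)c1cnoc1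
F5 | step 3 | (3Z)-2-(aminomethylidene)-3-[(2R)-2-hydroxypropyl]-6,6-dimethoxy-5-oxohept-3-enal | C[C@@H](O)C/C(=C/C(=O)C(C)(OC)OC)C(C=O)=CN
F6 | step 4 | (2S,7R)-2-[(tert-butyldimethylsilyl)oxy]-7-hydroxyoct-4-yn-3-one | C[C@@H](O)CC#CC(=O)[C@H](C)O[Si](C)(C)C(C)(C)C
F7 | step 4 | (2Z)-2-bromo-3-{[(2R,7S)-7-[(tert-butyldimethylsilyl)oxy]-6-oxooct-4-yn-2-yl]oxy}prop-2-enal | O=C/C(Br)=C/O[C@H](C)CC#CC(=O)[C@H](C)O[Si](C)(C)C(C)(C)C
F8 | step 4 | (2R,4E)-4-{(3S)-3-[(tert-butyldimethylsilyl)oxy]-2-oxobutylidene}-2-methyl-3,4-dihydro-2H-pyran-5-carbaldehyde | C[C@@H]1C/C(=C\C(=O)[C@H](C)O[Si](C)(C)C(C)(C)C)C(C=O)=CO1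
F9 | step 4 | (2R,4E)-4-[(3S)-3-hydroxy-2-oxobutylidene]-2-methyl-3,4-dihydro-2H-pyran-5-carbaldehyde | C[C@@H]1C/C(=C\C(=O)[C@H](C)O)C(C=O)=CO1
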